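**Retrosynthetic overview**

1. Gilluone B ⇒ ammonia condensation on the ring B β‑triketone and removal of a tert‑butoxycarbonyl blocking group on ring A; the CH2–C(quaternary) bond between the rings comes from Michael addition of a ring A dienolate to a ring B quinone‑methide‑type enone.
2. Each six‑membered ring ⇒ one‑carbon ring expansion (diazo‑carbon insertion with 1,2‑alkenyl shift) of a 4‑methoxycyclopent‑4‑ene‑1,3‑dione: with an acyl diazomethane for ring B (delivers the C‑acyl group), with a diazoacetate for ring A.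
3. Both five‑membered precursors ⇒ one enantiopure tertiary alcohol, which supplies the C(Me)(O) stereocentre of both rings.
4. That alcohol ⇒ enol ether of 3,5‑dimethylcyclopentane‑1,2,4‑trione ⇒ pentan‑3‑one + dimethyl oxalate; both acyl groups from (R)‑2‑methylbutanoic acid through one batch of its acid chloride.
5. Ring order: five‑membered carbocycle first, then ring B and ring A by parallel ring expansions, then union of the two rings.

Assumption: (+)‑(camphorsulfonyl)oxaziridine is taken to give the (S)‑alcohol in step 3 (its antipode is used if the sense is opposite); (trimethylsilyl)diazomethane, tert‑butyl diazoacetate and the oxaziridine are purchased reagents.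

Note on descriptors: the oxygenated quaternary carbon keeps its spatial arrangement from compound 5 to the target. Its CIP letter changes only because the neighbouring groups change.

**Route**

Step 1
Reactants: 1 pentan‑3‑one; 2 dimethyl oxalate
Product: 3 2‑hydroxy‑3,5‑dimethylcyclopent‑2‑ene‑1,4‑dione (enol form of 3,5‑dimethylcyclopentane‑1,2,4‑trione)
Conditions: NaOMe (2.2 equiv), MeOH, 0 °C to reflux; then 2 M HCl
Reagents that add atoms: none
Why: Double crossed Claisen condensation of both α‑carbons of the ketone with the two ester groups of the oxalate is the classical entry to 3,5‑dialkylcyclopentane‑1,2,4‑triones; the product is enolised, so no stereocentre is fixed.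

Step 2
Reactants: 3 2‑hydroxy‑3,5‑dimethylcyclopent‑2‑ene‑1,4‑dione
Product: 4 2‑methoxy‑3,5‑dimethylcyclopent‑2‑ene‑1,4‑dione
Conditions: MeOH, HC(OMe)3, TsOH·H2O (cat.), 50 °C
Reagents that add atoms: methanol, CO
Why: Acid‑catalysed enol etherification of a vinylogous acid (Fischer type) under equilibrating conditions gives the conjugated ene‑1,3‑dione enol ether and leaves one acidic C–H between the two ring carbonyls; this methoxy group ends up in both rings of the target.

Step 3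
Reactants: 4 2‑methoxy‑3,5‑dimethylcyclopent‑2‑ene‑1,4‑dione
Product: 5 (2S)‑2‑hydroxy‑4‑methoxy‑2,5‑dimethylcyclopent‑4‑ene‑1,3‑dione
Conditions: NaN(SiMe3)2, THF, −78 °C; then (+)‑(camphorsulfonyl)oxaziridine, −78 to −40 °C; aq. NH4Cl
Reagents that add atoms: (+)‑(camphorsulfonyl)oxaziridine, CC1(C)C2CCC13CS(=O)(=O)N4OC34C2
Why: Davis enolate hydroxylation with a chiral N‑sulfonyloxaziridine; the sodium ion sits between the enolate oxygen and the adjacent methoxy oxygen, so the reagent docks on one flank only and the camphor skeleton selects the face, setting the (S) tertiary carbinol that becomes the oxygenated quaternary carbon of both rings (enantiomeric purity raised by recrystallisation).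

Step 4
Reactants: 5 (2S)‑2‑hydroxy‑4‑methoxy‑2,5‑dimethylcyclopent‑4‑ene‑1,3‑dione
Product: 6 (2S)‑4‑(bromomethyl)‑2‑hydroxy‑5‑methoxy‑2‑methylcyclopent‑4‑ene‑1,3‑dione
Conditions: NBS, AIBN (cat.), PhCF3, 80 °C
Reagents that add atoms: N‑bromosuccinimide, O=C1CCC(=O)N1Br
Why: Wohl–Ziegler bromination; the only allylic C–H bonds are those of the methyl group on the enol‑ether double bond (as in 2‑methoxy‑3‑methylquinones), and the quaternary carbinol carbon is not touched.

Step 5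
Reactants: 7 (2R)‑2‑methylbutanoic acid
Product: 8 (2R)‑2‑methylbutanoyl chloride
Conditions: (COCl)2 (1.2 equiv), DMF (cat.), CH2Cl2, 0 °C to rt; short‑path distillation; one batch, divided between steps 6 and 8
Reagents that add atoms: oxalyl chloride, O=C(Cl)C(=O)Cl
Why: Vilsmeier‑type acid chloride formation under base‑free conditions, so no ketene forms and the α‑stereocentre is retained; the product is a distillable liquid that serves both acyl‑transfer steps.

Step 6
Reactants: 8 (2R)‑2‑methylbutanoyl chloride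
Product: 9 (3R)‑1‑diazo‑3‑methylpentan‑2‑one
Conditions: TMSCHN2 (2.2 equiv), THF–MeCN (1:1), 0 °C to rt
Reagents that add atoms: (trimethylsilyl)diazomethane, C[Si](C)(C)C=[N+]=[N-]
Why: Arndt–Eistert‑type acylation of the diazoalkane (Aoyama–Shioiri conditions); chloride removes the silyl group from the acyldiazonium intermediate, and with no amine base present no ketene forms, so the α‑stereocentre is retained.

Step 7
Reactants: 6 (2S)‑4‑(bromomethyl)‑2‑hydroxy‑5‑methoxy‑2‑methylcyclopent‑4‑ene‑1,3‑dione; 9 (3R)‑1‑diazo‑3‑methylpentan‑2‑one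
Product: 10 (6R)‑2‑(bromomethyl)‑5,6‑dihydroxy‑3‑methoxy‑6‑methyl‑4‑[(2R)‑2‑methylbutanoyl]cyclohexa‑2,4‑dien‑1‑one
Conditions: Sc(OTf)3 (15 mol%), 4 Å MS, CH2Cl2, −30 to 0 °C, slow addition of 9; used crude
Reagents that add atoms: none
Why: Proposed new method: Sc(OTf)3‑catalysed one‑carbon ring expansion in which an acyl diazomethane inserts its carbon into the C(=O)–C(OMe)= bond of a 4‑alkoxycyclopent‑4‑ene‑1,3‑dione; the Lewis acid binds the carbonyl next to the methoxy carbon (the only ketone not deactivated as a vinylogous ester, held by two‑point contact with the enol‑ether oxygen), the diazo carbon adds there, the electron‑rich alkenyl carbon makes the 1,2‑shift with loss of N2, and the product is drained off as the enolised β‑triketone; the closest known reaction type is the Lewis‑acid‑catalysed diazo ester homologation of cyclic ketones and isatins (Büchner–Curtius–Schlotterbeck/Roskamp type); the stereocentre is untouched.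

Step 8
Reactants: 5 (2S)‑2‑hydroxy‑4‑methoxy‑2,5‑dimethylcyclopent‑4‑ene‑1,3‑dione; 8 (2R)‑2‑methylbutanoyl chloride
Product: 11 (1S)‑3‑methoxy‑1,4‑dimethyl‑2,5‑dioxocyclopent‑3‑en‑1‑yl (2R)‑2‑methylbutanoate
Conditions: 8 (1.5 equiv), pyridine (3 equiv), DMAP (cat.), CH2Cl2, 0 °C to rt
Reagents that add atoms: none
Why: DMAP‑catalysed acylation (Steglich‑type acyl transfer through the acylpyridinium ion) of the acidic tertiary alcohol; pyridine is too weak a base to turn the acid chloride into a ketene, so the acyl α‑stereocentre is kept, and no new stereocentre is formed.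

Step 9
Reactants: 11 (1S)‑3‑methoxy‑1,4‑dimethyl‑2,5‑dioxocyclopent‑3‑en‑1‑yl (2R)‑2‑methylbutanoate
Product: 12 tert‑butyl (3R)‑2‑hydroxy‑6‑methoxy‑3,5‑dimethyl‑3‑{[(2R)‑2‑methylbutanoyl]oxy}‑4‑oxocyclohexa‑1,5‑diene‑1‑carboxylate
Conditions: tert‑butyl diazoacetate (1.3 equiv), Sc(OTf)3 (10 mol%), CH2Cl2, −40 to 0 °C
Reagents that add atoms: tert‑butyl diazoacetate, CC(C)(C)OC(=O)C=[N+]=[N-]
Why: Same ring expansion as in step 7, here with tert‑butyl diazoacetate, the diazo partner for which Sc(OTf)3‑catalysed ketone homologation (Roskamp/Büchner–Curtius–Schlotterbeck type) is best established; the diazo carbon again adds to the ketone next to the methoxy‑bearing carbon and the alkenyl carbon shifts, the enolised β‑keto ester keeps the new ring carbon blocked for step 10, and the stereocentre is untouched.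

Step 10
Reactants: 10 (6R)‑2‑(bromomethyl)‑5,6‑dihydroxy‑3‑methoxy‑6‑methyl‑4‑[(2R)‑2‑methylbutanoyl]cyclohexa‑2,4‑dien‑1‑one; 12 tert‑butyl (3R)‑2‑hydroxy‑6‑methoxy‑3,5‑dimethyl‑3‑{[(2R)‑2‑methylbutanoyl]oxy}‑4‑oxocyclohexa‑1,5‑diene‑1‑carboxylate
Product: 14 tert‑butyl (3R,5S)‑3‑({(5R)‑4,5‑dihydroxy‑2‑methoxy‑5‑methyl‑3‑[(2R)‑2‑methylbutanoyl]‑6‑oxocyclohexa‑1,3‑dien‑1‑yl}methyl)‑2‑methoxy‑3,5‑dimethyl‑5‑{[(2R)‑2‑methylbutanoyl]oxy}‑4,6‑dioxocyclohex‑1‑ene‑1‑carboxylate, via quinone‑methide‑type enone 13 (not isolated)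
Conditions: K2CO3 (2.5 equiv), MeCN, −20 to 0 °C, slow addition of 10 to 12 (1.2 equiv); then aq. citric acid
Reagents that add atoms: none
Why: Base‑induced vinylogous 1,6‑elimination of HBr from the enol gives the quinone‑methide‑type enone, which takes up the dienolate of 12 in a Michael addition at the methyl‑bearing carbon (the ester‑bearing carbon is blocked, as in alkylative dearomatisation of acylphloroglucinols) from the face opposite the acyloxy group, setting the (R) all‑carbon quaternary centre.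

Step 11
Reactants: 14 the tert‑butyl ester from step 10
Product: 16 (1R,3R)‑3‑({(5R)‑4,5‑dihydroxy‑2‑methoxy‑5‑methyl‑3‑[(2R)‑2‑methylbutanoyl]‑6‑oxocyclohexa‑1,3‑dien‑1‑yl}methyl)‑4‑methoxy‑1,3‑dimethyl‑2,6‑dioxocyclohex‑4‑en‑1‑yl (2R)‑2‑methylbutanoate, via carboxylic acid 15 (not isolated)
Conditions: TFA–CH2Cl2 (1:3), 0 °C to rt; then toluene, 50 °C
Reagents that add atoms: none
Why: Acidolysis of the tert‑butyl ester (E1 loss of isobutene) and protodecarboxylation of the vinylogous β‑keto acid by ipso‑protonation of the push–pull enol ether; the methyl enol ethers, the tertiary ester and the non‑ionisable tertiary alcohol survive anhydrous acid and no stereocentre is touched.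

Step 12
Reactants: 16 the triketone from step 11
Product: 17 Gilluone B, (1R,3R)‑3‑({(5R)‑4‑amino‑5‑hydroxy‑2‑methoxy‑5‑methyl‑3‑[(2R)‑2‑methylbutanoyl]‑6‑oxocyclohexa‑1,3‑dien‑1‑yl}methyl)‑4‑methoxy‑1,3‑dimethyl‑2,6‑dioxocyclohex‑4‑en‑1‑yl (2R)‑2‑methylbutanoate
Conditions: NH4OAc (5 equiv), MeOH, 40 °C
Reagents that add atoms: ammonium acetate, CC(=O)[O-].[NH4+]
Why: Enaminone formation: ammonia condenses with the enolised β‑triketone at the ring carbonyl, not at the hindered α‑branched side‑chain ketone, to give the hydrogen‑bonded vinylogous amide, while the buffered neutral medium spares the tertiary ester and the less activated methoxy enones.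

**Compound list**

1 | pentan‑3‑one | CCC(=O)CC | starting material
2 | dimethyl oxalate | COC(=O)C(=O)OC | starting material
3 | 2‑hydroxy‑3,5‑dimethylcyclopent‑2‑ene‑1,4‑dione (racemic, enol of the 1,2,4‑trione) | CC1=C(O)C(=O)C(C)C1=O | intermediate
4 | 2‑methoxy‑3,5‑dimethylcyclopent‑2‑ene‑1,4‑dione (racemic) | COC1=C(C)C(=O)C(C)C1=O | intermediate
5 | (2S)‑2‑hydroxy‑4‑methoxy‑2,5‑dimethylcyclopent‑4‑ene‑1,3‑dione | O=C1C(C)=C(OC)C(=O)[C@@]1(C)O | intermediate
6 | (2S)‑4‑(bromomethyl)‑2‑hydroxy‑5‑methoxy‑2‑methylcyclopent‑4‑ene‑1,3‑dione | O=C1C(CBr)=C(OC)C(=O)[C@@]1(C)O | intermediate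
7 | (2R)‑2‑methylbutanoic acid | CC[C@@H](C)C(=O)O | starting material
8 | (2R)‑2‑methylbutanoyl chloride | CC[C@@H](C)C(=O)Cl | intermediate
9 | (3R)‑1‑diazo‑3‑methylpentan‑2‑one | CC[C@@H](C)C(=O)C=[N+]=[N-] | intermediate
10 | (6R)‑2‑(bromomethyl)‑5,6‑dihydroxy‑3‑methoxy‑6‑methyl‑4‑[(2R)‑2‑methylbutanoyl]cyclohexa‑2,4‑dien‑1‑one | BrCC1=C(OC)C(C(=O)[C@H](C)CC)=C(O)[C@@](C)(O)C1=O | intermediate
11 | (1S)‑3‑methoxy‑1,4‑dimethyl‑2,5‑dioxocyclopent‑3‑en‑1‑yl (2R)‑2‑methylbutanoate | CC[C@@H](C)C(=O)O[C@]1(C)C(=O)C(OC)=C(C)C1=O | intermediate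
12 | tert‑butyl (3R)‑2‑hydroxy‑6‑methoxy‑3,5‑dimethyl‑3‑{[(2R)‑2‑methylbutanoyl]oxy}‑4‑oxocyclohexa‑1,5‑diene‑1‑carboxylate | CC[C@@H](C)C(=O)O[C@]1(C)C(O)=C(C(=O)OC(C)(C)C)C(OC)=C(C)C1=O | intermediate
13 | (6S)‑6‑hydroxy‑3‑methoxy‑6‑methyl‑2‑methylidene‑4‑[(2R)‑2‑methylbutanoyl]cyclohex‑3‑ene‑1,5‑dione | C=C1C(OC)=C(C(=O)[C@H](C)CC)C(=O)[C@@](C)(O)C1=O | intermediate
14 | tert‑butyl (3R,5S)‑3‑({(5R)‑4,5‑dihydroxy‑2‑methoxy‑5‑methyl‑3‑[(2R)‑2‑methylbutanoyl]‑6‑oxocyclohexa‑1,3‑dien‑1‑yl}methyl)‑2‑methoxy‑3,5‑dimethyl‑5‑{[(2R)‑2‑methylbutanoyl]oxy}‑4,6‑dioxocyclohex‑1‑ene‑1‑carboxylate | CC[C@@H](C)C(=O)O[C@]1(C)C(=O)C(C(=O)OC(C)(C)C)=C(OC)[C@@](C)(CC2=C(OC)C(C(=O)[C@H](C)CC)=C(O)[C@@](C)(O)C2=O)C1=O | intermediate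
15 | (3R,5S)‑3‑({(5R)‑4,5‑dihydroxy‑2‑methoxy‑5‑methyl‑3‑[(2R)‑2‑methylbutanoyl]‑6‑oxocyclohexa‑1,3‑dien‑1‑yl}methyl)‑2‑methoxy‑3,5‑dimethyl‑5‑{[(2R)‑2‑methylbutanoyl]oxy}‑4,6‑dioxocyclohex‑1‑ene‑1‑carboxylic acid | CC[C@@H](C)C(=O)O[C@]1(C)C(=O)C(C(=O)O)=C(OC)[C@@](C)(CC2=C(OC)C(C(=O)[C@H](C)CC)=C(O)[C@@](C)(O)C2=O)C1=O | intermediate
16 | (1R,3R)‑3‑({(5R)‑4,5‑dihydroxy‑2‑methoxy‑5‑methyl‑3‑[(2R)‑2‑methylbutanoyl]‑6‑oxocyclohexa‑1,3‑dien‑1‑yl}methyl)‑4‑methoxy‑1,3‑dimethyl‑2,6‑dioxocyclohex‑4‑en‑1‑yl (2R)‑2‑methylbutanoate | CC[C@@H](C)C(=O)O[C@]1(C)C(=O)C=C(OC)[C@@](C)(CC2=C(OC)C(C(=O)[C@H](C)CC)=C(O)[C@@](C)(O)C2=O)C1=O | intermediate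
17 | Gilluone B | CC[C@@H](C)C(=O)O[C@]1(C)C(=O)C=C(OC)[C@@](C)(CC2=C(OC)C(C(=O)[C@H](C)CC)=C(N)[C@@](C)(O)C2=O)C1=O | target

**Totals**

Total step count: 12.
Longest linear sequence: 8 steps (1, 2, 3, 4, 7, 10, 11, 12; the ring A branch 1, 2, 3, 8, 9, 10, 11, 12 is equally long).

**Three steps most likely to fail, with fallbacks**

The ring expansion of step 7 (the proposed new method) may fail because the acyl diazomethane is a weak nucleophile and can decompose under Lewis acid before it adds. The fallback sets out from 5 and comes back at 13, using established reactions. BF3·OEt2‑promoted TMSCHN2 homologation of 5 gives (6R)‑5,6‑dihydroxy‑3‑methoxy‑2,6‑dimethylcyclohexa‑2,4‑dien‑1‑one F3. C‑Acylation with 7 (DCC, DMAP; O‑acylation then DMAP‑induced O‑to‑C acyl transfer, standard for cyclic 1,3‑diones) gives (6R)‑5,6‑dihydroxy‑3‑methoxy‑2,6‑dimethyl‑4‑[(2R)‑2‑methylbutanoyl]cyclohexa‑2,4‑dien‑1‑one F4. NBS in CH2Cl2 brominates the methyl‑bearing enol carbon to (6R)‑2‑bromo‑6‑hydroxy‑3‑methoxy‑2,6‑dimethyl‑4‑[(2R)‑2‑methylbutanoyl]cyclohex‑3‑ene‑1,5‑dione F5. Et3N at −40 °C dehydrobrominates F5 to 13 just before 12 is added, and the route continues to 14.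

The enantioselective hydroxylation of step 3 may give low selectivity because the two flanks of the enolate differ only in a methoxy versus a methyl group. The fallback sets out from 4 and comes back at 5. The sodium enolate of 4 is oxidised with an achiral oxidant (dimethyldioxirane, acetone, −40 °C) to racemic 2‑hydroxy‑4‑methoxy‑2,5‑dimethylcyclopent‑4‑ene‑1,3‑dione F1. Preparative chromatography on a chiral phase then gives 5 and its mirror image (2R)‑2‑hydroxy‑4‑methoxy‑2,5‑dimethylcyclopent‑4‑ene‑1,3‑dione F2, which is set aside.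

The coupling of step 10 may suffer from self‑reaction of the enone 13, attack through oxygen or the ester‑bearing carbon, or a poor diastereomer ratio. The fallback sets out from 12 and 6 and comes back at 14. It forms the inter‑ring bond before ring B is enlarged: the potassium dienolate of 12 (K2CO3, MeCN, 0 °C) is alkylated in an SN2 reaction by the stable, neutral primary allylic bromide 6. This gives tert‑butyl (3R,5S)‑3‑{[(4S)‑4‑hydroxy‑2‑methoxy‑4‑methyl‑3,5‑dioxocyclopent‑1‑en‑1‑yl]methyl}‑2‑methoxy‑3,5‑dimethyl‑5‑{[(2R)‑2‑methylbutanoyl]oxy}‑4,6‑dioxocyclohex‑1‑ene‑1‑carboxylate F6. Its five‑membered ring is then enlarged with 9 under the step 7 conditions; the ring A ketones are either flanked by two quaternary carbons or deactivated as a vinylogous ester, so only ring B should react, giving 14.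

**Further compounds**

F1 | step 3 | racemic 2‑hydroxy‑4‑methoxy‑2,5‑dimethylcyclopent‑4‑ene‑1,3‑dione | O=C1C(C)=C(OC)C(=O)C1(C)O
F2 | step 3 | (2R)‑2‑hydroxy‑4‑methoxy‑2,5‑dimethylcyclopent‑4‑ene‑1,3‑dione | O=C1C(C)=C(OC)C(=O)[C@]1(C)O
F3 | step 7 | (6R)‑5,6‑dihydroxy‑3‑methoxy‑2,6‑dimethylcyclohexa‑2,4‑dien‑1‑one | CC1=C(OC)C=C(O)[C@@](C)(O)C1=O
F4 | step 7 | (6R)‑5,6‑dihydroxy‑3‑methoxy‑2,6‑dimethyl‑4‑[(2R)‑2‑methylbutanoyl]cyclohexa‑2,4‑dien‑1‑one | CC1=C(OC)C(C(=O)[C@H](C)CC)=C(O)[C@@](C)(O)C1=O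
F5 | step 7 | (6R)‑2‑bromo‑6‑hydroxy‑3‑methoxy‑2,6‑dimethyl‑4‑[(2R)‑2‑methylbutanoyl]cyclohex‑3‑ene‑1,5‑dione (both C2 epimers) | CC1(Br)C(OC)=C(C(=O)[C@H](C)CC)C(=O)[C@@](C)(O)C1=O
F6 | step 10 | tert‑butyl (3R,5S)‑3‑{[(4S)‑4‑hydroxy‑2‑methoxy‑4‑methyl‑3,5‑dioxocyclopent‑1‑en‑1‑yl]methyl}‑2‑methoxy‑3,5‑dimethyl‑5‑{[(2R)‑2‑methylbutanoyl]oxy}‑4,6‑dioxocyclohex‑1‑ene‑1‑carboxylate | CC[C@@H](C)C(=O)O[C@]1(C)C(=O)C(C(=O)OC(C)(C)C)=C(OC)[C@@](C)(CC2=C(OC)C(=O)[C@@](C)(O)C2=O)C1=O
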